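**Remark:** the target has no stereocentre, so only constitution and alkene geometry need control. Methoxyacetylene (12) is volatile and not a routine stock item, so it is made fresh in step 8.

## Analysis of the target

Betaethrin E is a diaryl ether of two tetrasubstituted benzene rings and contains no stereocentre. Ring A is numbered here as C1 (OH), C2 (H), C3 (OMe), C4 (H), C5 (CH2O-palmitoyl) and C6 (O-aryl). Ring B is a methyl 2-hydroxy-4-methylbenzoate that carries the ether oxygen at its other ortho position. The sensitive groups are the benzylic palmitate, the methyl salicylate ester and two free phenols. The ring A phenol sits next to the ether oxygen and faces the ring B ester, so base can drive lactonization to a seven-membered depsidone-type lactone or a Smiles-type aryl migration. The synthesis is hard for two reasons: the ether oxygen is flanked by three ortho substituents, and ring A has three different oxygen functions plus a carbon substituent in a 1,2,3,5 array. Substitution or metalation of a 3,5-dioxygenated benzyl alcohol would not reach C6 selectively. The strategy rests on the C1–C6 pattern of ring A: hydroxyl at C1, methoxy meta to it at C3, unsubstituted C2 and C4, and the aryloxy and CH2O groups on the adjacent carbons C6 and C5. This is the pattern a vinylketene–alkoxyalkyne benzannulation writes directly.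

## Retrosynthetic reasoning

**Target 21 to phenol 17.** The last bond cut is the oxygen–methoxymethyl bond on ring B (21 from 20). Keeping this phenol masked to the end denies the ring B oxygen any chance to trap ketenes or to acylate. Before that, the ester C–O bond is cut (20 from diol 18 and acid chloride 19). The C16 chain is thus introduced late and never meets enolate or diazo chemistry. Diol 18 comes from silyl ether 17 by desilylation. The forward steps must deprotect without base-driven lactonization and acylate the primary benzylic hydroxyl in preference to the hindered ring A phenol.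

**Phenol 17 to diazo enone 10 and alkyne 12.** Ring A is taken apart completely. Of its six ring bonds only C2–C3 (the triple bond of 12) and C5–C6 (the enone alkene of 10) exist beforehand. C1–C2, C3–C4 and C1–C6 are made by cycloaddition and electrocyclization, and C4–C5 arises from the 1,2-shift of the Wolff rearrangement. C1 is the ketone carbon of 10 and C4 its diazo carbon. This cut is preferred over any aryl–oxygen disconnection because it turns the congested diaryl ether into an aryl vinyl ether and places every ring A substituent by construction. The forward reaction needs one regiochemical decision, the orientation of 12 on the ketene.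

**Diazo enone 10 to methyl ketone 8.** The diazo group is traced back through the trifluoroacetyl-activated diketone 9 to methyl ketone 8. A methyl ketone is a sturdier handle than an acid chloride beside an enol ether. Diazo transfer through 9 is the established way to put a diazo group on the methyl side of an enone.

**Enone 8 to bromo enone 5 and phenol 7.** The vinyl C–O bond is cut. In the forward sense it forms by addition–elimination of a phenoxide on a β-bromo enone, which needs no metal and tolerates the ortho ester. Phenol 7 comes from the symmetric diol 6 by a single protection, so ring B is bought with all its carbons in place.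

**Bromo enone 5 to methyl vinyl ketone 1.** The C–Br bond is traced to bromination–dehydrobromination of enone 3 through dibromide 4. Enone 3 comes from alcohol 2 by silylation, and 2 from 1 by α-hydroxymethylation. The bulky silyl ether is chosen because it must survive a phenoxide, an amide base, light and heat, and then leave under neutral conditions.

**Alkyne 12 to acetal 11.** The triple bond is traced to a double elimination from the chloro acetal 11, which gives the volatile alkyne just before use.

## Alternatives that were turned down

**Alternative 1: spiro-aldol on a coumaranone, then retro-Claisen.**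
- Disconnection: ring A is cut between C6 and C5. The ring B ester carbon is tied back to C6 as the ketone of a coumaranone.
- Forward key step: mild base enolizes C2 of the acylcoumaranone A1, which adds to the side-chain ketone and dehydrates to the spiro cyclohexa-2,4-dienone A2 (racemic). A separate methoxide retro-Claisen then opens the five-membered ketone to 17.
- For: it is entirely thermal and uses no diazo compound, azide or volatile alkyne. The ether oxygen is in place from the start. The ring opening reveals the methyl ester and the ring A phenol in one stroke. On safety and on freedom from photochemistry this route is stronger than the chosen one.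
- Against: A1 is a chain of four carbonyl-level carbons with three enolizable sites. Its assembly needs a C-acylation of a coumaranone (O-acylation competes) with a vinylogous ester that also carries an α-silyloxy ketone. In the ring closure the doubly activated side-chain methylene can enolize and attack the wrong carbonyl. The cross-conjugated spiro dienone A2 is prone to migration before it is opened.
- Comparison: two operations are needed where the chosen route needs one, and the precursor is harder to make than 10. The chosen strategy offers in exchange a linear precursor from an addition–elimination and substituent placement governed by the polarity of one reagent.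

**Alternative 2: ring B from a 2-pyrone by cycloaddition and decarboxylation.**
- Disconnection: ring B is cut into a pyrone diene and a two-carbon ketene acetal.
- Forward key step: the 4-aryloxy pyrone ester A4 reacts with ketene bis(trimethylsilyl) acetal A5. The CH2 carbon of A5 bonds to pyrone C6 and the acetal carbon to C3. Decarboxylation and loss of silanol give salicylate A6.
- For: inverse-demand cycloaddition of 3-carboalkoxy pyrones with ketene acetals is dependable in regiochemistry. A6 has the ring B phenol free and the ring A phenol protected, so the later acylation would face only a hydrogen-bonded salicylate hydroxyl. That is an easier selectivity problem than the one in the chosen route.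
- Against: the effort goes into the ring that can be bought (6). The hard ring A must still be supplied as phenol A3, whose 1,2,3,5 pattern is the unsolved problem of the target. The 4-aryloxy group makes the pyrone a vinylogous carbonate and a poorer diene. Attaching the hindered A3 to C4 of a pyrone is a further uncertain step.
- Comparison: the chosen strategy builds the difficult ring and buys the easy one, and so needs fewer steps overall.

**Alternative 3: aryne insertion into an aryl methyl carbonate.**
- Disconnection: the ring B–oxygen bond and the ring B–ester bond are both cut, leading to an aryne and a ring A carbonate.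
- Forward key step: fluoride releases the 3-alkoxyaryne from silyl triflate A7. The aryloxy oxygen of carbonate A8 adds at the aryne carbon remote from the alkoxy group, and the aryl anion takes the methoxycarbonyl group, giving the fully protected diaryl ether A9.
- For: it is the most convergent of the plans. It forms the hindered C–O bond and the adjacent C–C bond under mild conditions, with regiochemistry set by the alkoxy group of the aryne. On convergence it beats the chosen route.
- Against: both partners are multistep compounds. A8 again requires phenol A3. A7 needs a silylation–triflation sequence on an orcinol-type ring. Insertion into an aryl carbonate O–C bond is less secure than insertion into C–C or N–C bonds; simple O-arylation with protonation, which gives an ether without the ester, is the likely leak. Fluoride also threatens the silyl ether.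
- Comparison: the chosen strategy needs no independent ring A synthesis at all, which outweighs its linearity.

Key step: step 9

## Route

**Step 1**
Reactants: 1 methyl vinyl ketone
Product: 2 3-(hydroxymethyl)but-3-en-2-one
Conditions: aq. CH2O (37%), DABCO (cat.), THF–H2O, rt
Reagents that add atoms: formaldehyde, C=O
Why: Baylis–Hillman reaction; the amine adds to the enone and the resulting enolate is captured by the unhindered aldehyde, which is used in excess to outrun enone dimerization.

**Step 2**
Reactants: 2 3-(hydroxymethyl)but-3-en-2-one
Product: 3 3-{[(triisopropylsilyl)oxy]methyl}but-3-en-2-one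
Conditions: i-Pr3SiOTf, 2,6-lutidine, CH2Cl2, −78 °C
Reagents that add atoms: triisopropylsilyl trifluoromethanesulfonate, CC(C)[Si](OS(=O)(=O)C(F)(F)F)(C(C)C)C(C)C
Why: Silylation of a primary alcohol with a silyl triflate and a non-nucleophilic base, which cannot add to the enone.

**Step 3**
Reactants: 3 3-{[(triisopropylsilyl)oxy]methyl}but-3-en-2-one
Product: 5 (E)-4-bromo-3-{[(triisopropylsilyl)oxy]methyl}but-3-en-2-one, via dibromide 4 (not isolated)
Conditions: Br2, CH2Cl2, −78 → 0 °C; then Et3N, 0 °C → rt
Reagents that add atoms: bromine, BrBr
Why: Bromine addition to the 1,1-disubstituted alkene followed by E2 loss of HBr from the carbonyl-activated tertiary bromide, as in the preparation of 3-bromomethacrylates; the more acidic BrCH2 hydrogen is removed and bromine ends trans to the acetyl group.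

**Step 4**
Reactants: 6 methyl 2,6-dihydroxy-4-methylbenzoate
Product: 7 methyl 2-hydroxy-6-(methoxymethoxy)-4-methylbenzoate
Conditions: MeOCH2Cl (1.0 equiv), i-Pr2NEt, CH2Cl2, 0 °C
Reagents that add atoms: chloromethyl methyl ether, COCCl
Why: Mono-alkylation of a symmetric bis-phenol; after the first alkylation the remaining hydroxyl is locked in a hydrogen bond to the ester and reacts more slowly, which should favour the monoether.

**Step 5**
Reactants: 5 (E)-4-bromo-3-{[(triisopropylsilyl)oxy]methyl}but-3-en-2-one; 7 methyl 2-hydroxy-6-(methoxymethoxy)-4-methylbenzoate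
Product: 8 methyl 2-(methoxymethoxy)-4-methyl-6-{[(1E)-3-oxo-2-{[(triisopropylsilyl)oxy]methyl}but-1-en-1-yl]oxy}benzoate
Conditions: Cs2CO3, DMF, 0 °C → rt
Reagents that add atoms: none
Why: Nucleophilic vinylic substitution by addition–elimination; the phenoxide adds to the β-carbon and bromide leaves from the enolate, with the E isomer (aryloxy trans to acetyl) expected by retention and by equilibration.

**Step 6**
Reactants: 8 aryloxy enone (methyl ketone)
Product: 9 methyl 2-(methoxymethoxy)-4-methyl-6-{[(1E)-6,6,6-trifluoro-3,5-dioxo-2-{[(triisopropylsilyl)oxy]methyl}hex-1-en-1-yl]oxy}benzoate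
Conditions: LiN(SiMe3)2, THF, −78 °C; CF3CO2CH2CF3; aq. HCl work-up; used crude
Reagents that add atoms: 2,2,2-trifluoroethyl trifluoroacetate, FC(F)(F)COC(=O)C(F)(F)F
Why: Kinetic deprotonation of the methyl group and Claisen-type trifluoroacetylation; the hindered benzoate has no α-hydrogen and is inert at this temperature.

**Step 7**
Reactants: 9 trifluoroacetyl diketone
Product: 10 methyl 2-{[(1E)-4-diazo-3-oxo-2-{[(triisopropylsilyl)oxy]methyl}but-1-en-1-yl]oxy}-6-(methoxymethoxy)-4-methylbenzoate
Conditions: MeSO2N3, Et3N, H2O (1 equiv), MeCN, rt
Reagents that add atoms: methanesulfonyl azide, CS(=O)(=O)N=[N+]=[N-]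
Why: Detrifluoroacetylative diazo transfer; the diketone enolate adds to the azide and the adduct fragments with transfer of the trifluoroacetyl group to the sulfonamide nitrogen, the standard route to diazomethyl ketones of enones.

**Step 8**
Reactants: 11 chloroacetaldehyde dimethyl acetal
Product: 12 methoxyacetylene
Conditions: NaNH2 (3 equiv), liq. NH3, −33 °C; evaporate NH3; cold satd aq. NaCl; distil into a cold trap
Reagents that add atoms: none
Why: Double elimination (HCl, then methanol) from the α-chloro acetal gives the sodium alkynide, which is hydrolysed to the alkoxyalkyne; this is the classical preparation of alkoxyacetylenes.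

**Step 9**
Reactants: 10 diazo enone; 12 methoxyacetylene
Product: 17 methyl 2-[2-hydroxy-4-methoxy-6-{[(triisopropylsilyl)oxy]methyl}phenoxy]-6-(methoxymethoxy)-4-methylbenzoate, via vinylketene 13 (not isolated), via 4-alkenyl-3-methoxycyclobutenone 14 (not isolated), via dienylketene 15 (not isolated), via cyclohexa-2,4-dienone 16 (not isolated)
Conditions: 12 (4 equiv), hν (300 nm lamps, Pyrex), ClCH2CH2Cl, sealed vessel, 10–15 °C; then 80 °C
Reagents that add atoms: none
Why: Excitation of 10 expels nitrogen with a concerted 1,2-shift of the alkenyl group (Wolff rearrangement), which moves C5 from the carbonyl carbon C1 to the former diazo carbon C4 and gives vinylketene 13. Ketene–alkyne (2+2) cycloaddition of 13 with 12 forms C1–C2 and C3–C4 and gives cyclobutenone 14. On warming, 14 opens reversibly by four-electron conrotatory cleavage of C1–C4 to dienylketene 15; the isomer with the ketenyl carbon and the alkenyl group cis closes ring A by thermal disrotatory six-electron electrocyclization (C1–C6) to dienone 16, which tautomerizes to phenol 17. The closest known reaction is the Danheiser benzannulation in its diazo ketone form with alkoxy- and silyloxyalkynes. No stereocentre survives, since the sp3 carbons of 14 and 16 are racemic and are flattened on aromatization. The selectivity needed is the orientation of the (2+2) step, and it is secured by the polarization of 12: its nucleophilic CH carbon bonds to the electrophilic ketene carbon C1, which puts methoxy meta and aryloxy ortho to the new hydroxyl. The E geometry of 10 keeps the aryloxy group on the outside of the closing terminus, excess alkyne and dilution limit capture of ketenes by the phenol formed, and Pyrex-filtered light is absorbed by the diazo enone rather than by the benzoate.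

**Step 10**
Reactants: 17 silyl ether phenol
Product: 18 methyl 2-[2-hydroxy-6-(hydroxymethyl)-4-methoxyphenoxy]-6-(methoxymethoxy)-4-methylbenzoate
Conditions: Bu4NF, AcOH, THF, 0 °C → rt
Reagents that add atoms: none
Why: Fluoride-induced desilylation; the acetic acid buffer keeps the ring A phenol protonated and so suppresses lactonization onto the ring B ester and aryl migration.

**Step 11**
Reactants: 18 diol; 19 palmitoyl chloride
Product: 20 methyl 2-{2-[(hexadecanoyloxy)methyl]-6-hydroxy-4-methoxyphenoxy}-6-(methoxymethoxy)-4-methylbenzoate
Conditions: 19 (1.05 equiv), 2,4,6-collidine, CH2Cl2, −40 → 0 °C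
Reagents that add atoms: none
Why: Chemoselective O-acylation; with a base too weak to form phenoxide the primary benzylic hydroxyl is the better nucleophile, and the phenol is shielded by the neighbouring aryloxy group.

**Step 12**
Reactants: 20 methoxymethyl ether
Product: 21 betaethrin E, methyl 2-{2-[(hexadecanoyloxy)methyl]-6-hydroxy-4-methoxyphenoxy}-6-hydroxy-4-methylbenzoate
Conditions: CF3CO2H–CH2Cl2 (1:9), 0 °C; aqueous work-up
Reagents that add atoms: none
Why: Acid cleavage of an aryl methoxymethyl ether through the oxocarbenium ion, helped by the ortho ester; the benzylic palmitate has no strongly cation-stabilizing para donor and, like the methyl ester and the diaryl ether, should survive brief dilute acid.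

## Compound list

1 | methyl vinyl ketone (but-3-en-2-one) | CC(=O)C=C | starting material
2 | 3-(hydroxymethyl)but-3-en-2-one | CC(=O)C(=C)CO | intermediate
3 | 3-{[(triisopropylsilyl)oxy]methyl}but-3-en-2-one | CC(=O)C(=C)CO[Si](C(C)C)(C(C)C)C(C)C | intermediate
4 | 3,4-dibromo-3-{[(triisopropylsilyl)oxy]methyl}butan-2-one (racemic, not isolated) | CC(=O)C(Br)(CBr)CO[Si](C(C)C)(C(C)C)C(C)C | intermediate
5 | (E)-4-bromo-3-{[(triisopropylsilyl)oxy]methyl}but-3-en-2-one | CC(=O)/C(CO[Si](C(C)C)(C(C)C)C(C)C)=C/Br | intermediate
6 | methyl 2,6-dihydroxy-4-methylbenzoate | COC(=O)c1c(O)cc(C)cc1O | starting material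
7 | methyl 2-hydroxy-6-(methoxymethoxy)-4-methylbenzoate | COC(=O)c1c(O)cc(C)cc1OCOC | intermediate
8 | methyl 2-(methoxymethoxy)-4-methyl-6-{[(1E)-3-oxo-2-{[(triisopropylsilyl)oxy]methyl}but-1-en-1-yl]oxy}benzoate | CC(=O)/C(CO[Si](C(C)C)(C(C)C)C(C)C)=C/Oc1cc(C)cc(OCOC)c1C(=O)OC | intermediate
9 | methyl 2-(methoxymethoxy)-4-methyl-6-{[(1E)-6,6,6-trifluoro-3,5-dioxo-2-{[(triisopropylsilyl)oxy]methyl}hex-1-en-1-yl]oxy}benzoate (drawn as the diketone) | O=C(CC(=O)C(F)(F)F)/C(CO[Si](C(C)C)(C(C)C)C(C)C)=C/Oc1cc(C)cc(OCOC)c1C(=O)OC | intermediate
10 | methyl 2-{[(1E)-4-diazo-3-oxo-2-{[(triisopropylsilyl)oxy]methyl}but-1-en-1-yl]oxy}-6-(methoxymethoxy)-4-methylbenzoate | [N-]=[N+]=CC(=O)/C(CO[Si](C(C)C)(C(C)C)C(C)C)=C/Oc1cc(C)cc(OCOC)c1C(=O)OC | intermediate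
11 | chloroacetaldehyde dimethyl acetal (2-chloro-1,1-dimethoxyethane) | COC(CCl)OC | starting material
12 | methoxyacetylene (methoxyethyne) | COC#C | intermediate
13 | vinylketene, methyl 2-(methoxymethoxy)-4-methyl-6-{[(1Z)-4-oxo-2-{[(triisopropylsilyl)oxy]methyl}buta-1,3-dien-1-yl]oxy}benzoate (aryloxy trans to the ketenyl carbon; not isolated) | O=C=C/C(CO[Si](C(C)C)(C(C)C)C(C)C)=C/Oc1cc(C)cc(OCOC)c1C(=O)OC | intermediate
14 | 3-methoxy-4-alkenylcyclobut-2-en-1-one carrying the 1-aryloxy-3-(silyloxy)prop-1-en-2-yl group at C4 (racemic, not isolated) | O=C1C=C(OC)C1/C(CO[Si](C(C)C)(C(C)C)C(C)C)=C/Oc2cc(C)cc(OCOC)c2C(=O)OC | intermediate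
15 | dienylketene, 6-aryloxy-3-methoxy-5-(silyloxymethyl)hexa-1,3,5-trien-1-one with the ketenyl carbon and C5 cis on the central double bond (not isolated) | O=C=C/C(OC)=C\C(CO[Si](C(C)C)(C(C)C)C(C)C)=C\Oc1cc(C)cc(OCOC)c1C(=O)OC | intermediate
16 | 6-aryloxy-3-methoxy-5-{[(triisopropylsilyl)oxy]methyl}cyclohexa-2,4-dien-1-one (racemic, not isolated) | O=C1C=C(OC)C=C(CO[Si](C(C)C)(C(C)C)C(C)C)C1Oc2cc(C)cc(OCOC)c2C(=O)OC | intermediate
17 | methyl 2-[2-hydroxy-4-methoxy-6-{[(triisopropylsilyl)oxy]methyl}phenoxy]-6-(methoxymethoxy)-4-methylbenzoate | COc1cc(O)c(Oc2cc(C)cc(OCOC)c2C(=O)OC)c(CO[Si](C(C)C)(C(C)C)C(C)C)c1 | intermediate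
18 | methyl 2-[2-hydroxy-6-(hydroxymethyl)-4-methoxyphenoxy]-6-(methoxymethoxy)-4-methylbenzoate | COc1cc(O)c(Oc2cc(C)cc(OCOC)c2C(=O)OC)c(CO)c1 | intermediate
19 | palmitoyl chloride (hexadecanoyl chloride) | CCCCCCCCCCCCCCCC(=O)Cl | starting material
20 | methyl 2-{2-[(hexadecanoyloxy)methyl]-6-hydroxy-4-methoxyphenoxy}-6-(methoxymethoxy)-4-methylbenzoate | CCCCCCCCCCCCCCCC(=O)OCc1cc(OC)cc(O)c1Oc1cc(C)cc(OCOC)c1C(=O)OC | intermediate
21 | betaethrin E, methyl 2-{2-[(hexadecanoyloxy)methyl]-6-hydroxy-4-methoxyphenoxy}-6-hydroxy-4-methylbenzoate | CCCCCCCCCCCCCCCC(=O)OCc1cc(OC)cc(O)c1Oc1cc(C)cc(O)c1C(=O)OC | target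

## Step count and least certain steps

Total step count: 12. Longest linear sequence: 10 steps (steps 1, 2, 3, 5, 6, 7, 9, 10, 11, 12).

**Step 9 (key step).**
- Most likely to go wrong: photodegradation of the push–pull aryloxy enone and of the diaryl ether formed; light-driven E/Z isomerization that turns the aryloxy group to the inside of the closing terminus and slows ring closure; and slow capture of the vinylketene by a volatile alkyne, so that ketene dimerization or acylation of the product phenol takes over.
- Fallback: ketene formation is separated from irradiation. It sets out from 10. A Wolff rearrangement in the dark (AgO2CPh cat., Et3N, THF–H2O) should give the homologous acid (Z)-4-aryloxy-3-{[(triisopropylsilyl)oxy]methyl}but-3-enoic acid F1. Neutral chlorination with 1-chloro-N,N,2-trimethylprop-1-en-1-amine gives the acid chloride F2. Slow addition of Et3N to F2 and excess 12 in toluene (0 °C → rt) generates the same vinylketene 13 by dehydrochlorination, which is captured as cyclobutenone 14. Heating at 80–110 °C carries 14 through 15 and 16, and the route is rejoined at 17.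

**Step 3.**
- Most likely to go wrong: loss of HBr in the wrong direction (towards the silyloxymethyl group, giving a silyl enol ether), or enolization on the methyl side of the tertiary α-bromo ketone followed by Favorskii-type collapse; adventitious HBr may also loosen the silyl ether.
- Fallback: the substituents are placed by reactions with fixed regiochemistry. It sets out from 7. Amine-catalysed conjugate addition of 7 to but-3-yn-2-one (DABCO cat., CH2Cl2) gives the (E)-aryloxy enone F3. α-Iodination with N-iodosuccinimide (MeCN) gives the (Z)-iodo enone F4. Stille coupling with (tributylstannyl)methanol (Pd(PPh3)4, dioxane, 80 °C) gives the hydroxymethyl enone F5. Silylation (i-Pr3SiCl, imidazole, DMF) rejoins the route at 8.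

**Step 6 (with step 7).**
- Most likely to go wrong: O-acylation of the enolate; proton transfer from the vinylogous CH2O position; displacement of the aryloxide by the trifluoroethoxide set free; or retro-Claisen loss of the trifluoroacetyl group on work-up.
- Fallback: the acyl-activated diketone is avoided. It sets out from 8. Deprotonation with LiN(SiMe3)2 in the presence of Me3SiCl (THF, −78 °C) traps the enolate as it forms and gives the 2-silyloxy diene F6. N-Bromosuccinimide converts F6 into the bromomethyl ketone F7. N,N'-Ditosylhydrazine and DBU (THF, 0 °C) turn the bromide into the diazo group, and the route is rejoined at 10.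

**Step 11.**
- Most likely to go wrong: competing or double acylation at the ring A phenol, and base-promoted attack of that phenol on the ring B ester.
- Fallback: the phenol is masked first. It sets out from 17. Alkylation with MeOCH2Cl and i-Pr2NEt gives the bis(methoxymethyl) silyl ether F8. Bu4NF gives the benzylic alcohol F9. Acylation with 19 (Et3N, DMAP) gives the bis(methoxymethyl) palmitate F10. CF3CO2H–CH2Cl2 removes both acetals, and the route is rejoined at 21.

## Further compounds

F1 | step 9 | (Z)-4-[2-(methoxycarbonyl)-3-(methoxymethoxy)-5-methylphenoxy]-3-{[(triisopropylsilyl)oxy]methyl}but-3-enoic acid | OC(=O)C/C(CO[Si](C(C)C)(C(C)C)C(C)C)=C/Oc1cc(C)cc(OCOC)c1C(=O)OC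
F2 | step 9 | (Z)-4-[2-(methoxycarbonyl)-3-(methoxymethoxy)-5-methylphenoxy]-3-{[(triisopropylsilyl)oxy]methyl}but-3-enoyl chloride | ClC(=O)C/C(CO[Si](C(C)C)(C(C)C)C(C)C)=C/Oc1cc(C)cc(OCOC)c1C(=O)OC
F3 | step 3 | methyl 2-(methoxymethoxy)-4-methyl-6-{[(1E)-3-oxobut-1-en-1-yl]oxy}benzoate | CC(=O)/C=C/Oc1cc(C)cc(OCOC)c1C(=O)OC
F4 | step 3 | methyl 2-{[(1Z)-2-iodo-3-oxobut-1-en-1-yl]oxy}-6-(methoxymethoxy)-4-methylbenzoate | CC(=O)/C(I)=C/Oc1cc(C)cc(OCOC)c1C(=O)OC
F5 | step 3 | methyl 2-{[(1E)-2-(hydroxymethyl)-3-oxobut-1-en-1-yl]oxy}-6-(methoxymethoxy)-4-methylbenzoate | CC(=O)/C(CO)=C/Oc1cc(C)cc(OCOC)c1C(=O)OC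
F6 | step 6 | methyl 2-(methoxymethoxy)-4-methyl-6-{[(1E)-2-{[(triisopropylsilyl)oxy]methyl}-3-[(trimethylsilyl)oxy]buta-1,3-dien-1-yl]oxy}benzoate | C=C(O[Si](C)(C)C)/C(CO[Si](C(C)C)(C(C)C)C(C)C)=C/Oc1cc(C)cc(OCOC)c1C(=O)OC
F7 | step 6 | methyl 2-{[(1E)-4-bromo-3-oxo-2-{[(triisopropylsilyl)oxy]methyl}but-1-en-1-yl]oxy}-6-(methoxymethoxy)-4-methylbenzoate | BrCC(=O)/C(CO[Si](C(C)C)(C(C)C)C(C)C)=C/Oc1cc(C)cc(OCOC)c1C(=O)OC
F8 | step 11 | methyl 2-[4-methoxy-2-(methoxymethoxy)-6-{[(triisopropylsilyl)oxy]methyl}phenoxy]-6-(methoxymethoxy)-4-methylbenzoate | COCOc1cc(OC)cc(CO[Si](C(C)C)(C(C)C)C(C)C)c1Oc1cc(C)cc(OCOC)c1C(=O)OC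
F9 | step 11 | methyl 2-[2-(hydroxymethyl)-4-methoxy-6-(methoxymethoxy)phenoxy]-6-(methoxymethoxy)-4-methylbenzoate | COCOc1cc(OC)cc(CO)c1Oc1cc(C)cc(OCOC)c1C(=O)OC
F10 | step 11 | methyl 2-{2-[(hexadecanoyloxy)methyl]-4-methoxy-6-(methoxymethoxy)phenoxy}-6-(methoxymethoxy)-4-methylbenzoate | CCCCCCCCCCCCCCCC(=O)OCc1cc(OC)cc(OCOC)c1Oc1cc(C)cc(OCOC)c1C(=O)OC
A1 | alternative 1 | 2-{3-methoxy-5-oxo-6-[(triisopropylsilyl)oxy]hex-2-enoyl}-4-(methoxymethoxy)-6-methylbenzofuran-3(2H)-one (racemic) | COC(=CC(=O)C1Oc2cc(C)cc(OCOC)c2C1=O)CC(=O)CO[Si](C(C)C)(C(C)C)C(C)C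
A2 | alternative 1 | protected spiro grisadienone, spiro[benzofuran-2(3H),1'-cyclohexa-2',4'-diene]-3,6'-dione with 4'-methoxy, 2'-(silyloxymethyl), 4-(methoxymethoxy) and 6-methyl groups (racemic) | COC1=CC(=O)C2(Oc3cc(C)cc(OCOC)c3C2=O)C(CO[Si](C(C)C)(C(C)C)C(C)C)=C1
A3 | alternative 2 | 4-methoxy-2-(methoxymethoxy)-6-{[(triisopropylsilyl)oxy]methyl}phenol | Oc1c(CO[Si](C(C)C)(C(C)C)C(C)C)cc(OC)cc1OCOC
A4 | alternative 2 | methyl 4-[4-methoxy-2-(methoxymethoxy)-6-{[(triisopropylsilyl)oxy]methyl}phenoxy]-6-methyl-2-oxo-2H-pyran-3-carboxylate | COC(=O)C1=C(Oc2c(CO[Si](C(C)C)(C(C)C)C(C)C)cc(OC)cc2OCOC)C=C(C)OC1=O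
A5 | alternative 2 | ketene bis(trimethylsilyl) acetal, 1,1-bis[(trimethylsilyl)oxy]ethene | C=C(O[Si](C)(C)C)O[Si](C)(C)C
A6 | alternative 2 | methyl 2-hydroxy-6-[4-methoxy-2-(methoxymethoxy)-6-{[(triisopropylsilyl)oxy]methyl}phenoxy]-4-methylbenzoate | COC(=O)c1c(O)cc(C)cc1Oc1c(CO[Si](C(C)C)(C(C)C)C(C)C)cc(OC)cc1OCOC
A7 | alternative 3 | 3-(methoxymethoxy)-5-methyl-2-(trimethylsilyl)phenyl trifluoromethanesulfonate | COCOc1cc(C)cc(OS(=O)(=O)C(F)(F)F)c1[Si](C)(C)C
A8 | alternative 3 | 4-methoxy-2-(methoxymethoxy)-6-{[(triisopropylsilyl)oxy]methyl}phenyl methyl carbonate | COC(=O)Oc1c(CO[Si](C(C)C)(C(C)C)C(C)C)cc(OC)cc1OCOC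
A9 | alternative 3 | methyl 2-[4-methoxy-2-(methoxymethoxy)-6-{[(triisopropylsilyl)oxy]methyl}phenoxy]-6-(methoxymethoxy)-4-methylbenzoate | COC(=O)c1c(OCOC)cc(C)cc1Oc1c(CO[Si](C(C)C)(C(C)C)C(C)C)cc(OC)cc1OCOC
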